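**Plan**
- **Cuts:** the retrosynthesis cuts the lactone bond C1–O(C17) first, then C17–C18, then C23–C24. The C1–C17 half is taken apart at C2=C3, C4–C5, C6=C7, the oxazole ring (C8–C10) and C15–C16.
- **Enabling feature:** C24 is a lone quaternary carbinol bearing OH, CH3, the C25 carboxyl and the C23 methylene, so it is lactic acid alkylated at its α-carbon. It lies in the open side chain, seven bonds beyond C17 of the macrolactone, where no ring stereocentre can reach it. It is therefore made separately from (R)-lactic acid through the enolate of its cis tert-butyl dioxolanone.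
- **Forward order:** steps 1–10 build the side chain C18–C25. Steps 11–26 build C10–C17 from (S)-citronellal, close the oxazole (ring A) in step 18 and grow the chain to C1. Step 27 joins C17–C18, step 29 closes the macrolactone (ring B), and step 30 removes all silicon groups.
- **Stereocentres:** C24 comes from (R)-lactic acid, relayed by the acetal carbon, and C13 from (S)-citronellal. C15/C16 come from an Evans syn glycolate aldol, C4/C5 from a Brown (Z)-crotylboration, and C17 from Felkin–Anh addition next to the C16 silyloxy group.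
- **Alkenes:** 21Z comes from cis-butenediol, 18E from syn carboalumination, 6E from a Horner–Wadsworth–Emmons reaction and 2E from cross metathesis.

Key step: step 8

Assumption: carbons are numbered from the lactone carbonyl C1 through the oxazole (C8 = ring C4, C9 = ring C5, C10 = ring C2) to the carboxyl C25. Ring B has 18 members counted through the oxazole nitrogen and 19 counted through C9 and the ring oxygen. All starting materials are taken as purchasable in enantiopure form.

Step 1
Reactants: 1 (R)-lactic acid; 2 pivalaldehyde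
Product: 3 (2R,5R)-2-tert-butyl-5-methyl-1,3-dioxolan-4-one (cis)
Conditions: TsOH·H2O (cat.), H2SO4 (cat.), pentane, reflux, Dean–Stark trap; crystallisation from pentane–Et2O, −78 °C
Reagents that add atoms: none
Why: Acid-catalysed acetalisation with azeotropic removal of water should favour the cis acetal (tert-butyl and methyl on the same ring face), and crystallisation should free it from the trans isomer, so that the C24 configuration is copied onto the acetal carbon before step 8 erases it.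

Step 2
Reactants: 4 cis-but-2-ene-1,4-diol
Product: 5 (Z)-4-(tert-butyldimethylsilyloxy)but-2-en-1-ol
Conditions: TBSCl (1 equiv), imidazole, THF, 0 °C → rt, 4 in threefold excess
Reagents that add atoms: tert-butyldimethylsilyl chloride, CC(C)(C)[Si](C)(C)Cl
Why: Statistical monosilylation of a cheap symmetrical diol taken in excess should give mainly the monoether, and the Z alkene that becomes C21=C22 is bought with 4.

Step 3
Reactants: 5 (Z)-4-(tert-butyldimethylsilyloxy)but-2-en-1-ol
Product: 6 (Z)-1-bromo-4-(tert-butyldimethylsilyloxy)but-2-ene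
Conditions: CBr4, PPh3, CH2Cl2, −20 → 0 °C
Reagents that add atoms: carbon tetrabromide, BrC(Br)(Br)Br
Why: The Appel reaction replaces the primary allylic hydroxyl by bromide through SN2 attack on an oxyphosphonium ion under neutral conditions, which should leave the Z geometry and the silyl ether intact.

Step 4
Reactants: 6 (Z)-1-bromo-4-(tert-butyldimethylsilyloxy)but-2-ene; 7 ethynyltrimethylsilane
Product: 8 tert-butyldimethyl{[(Z)-6-(trimethylsilyl)hex-2-en-5-yn-1-yl]oxy}silane
Conditions: CuI, NaI, K2CO3, DMF, rt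
Reagents that add atoms: none
Why: Copper-mediated coupling of a terminal alkyne with a primary allylic halide (alkynylcopper allylation) should form C19–C20 at the unhindered primary carbon and give the skipped enyne with the Z alkene unchanged.

Step 5
Reactants: 8 tert-butyldimethyl{[(Z)-6-(trimethylsilyl)hex-2-en-5-yn-1-yl]oxy}silane
Product: 9 (Z)-hex-2-en-5-yn-1-ol
Conditions: Bu4NF, AcOH, THF, 0 °C → rt
Reagents that add atoms: none
Why: Fluoride-induced desilylation cleaves the O–Si and the alkynyl C–Si bond in one operation, and the acetic acid buffer should stop base-induced migration of the skipped enyne into conjugation.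

Step 6
Reactants: 9 (Z)-hex-2-en-5-yn-1-ol
Product: 11 (2Z,5E)-6-iodo-5-methylhexa-2,5-dien-1-ol, via alkenylalane 10 (not isolated)
Conditions: Me3Al (3 equiv), Cp2ZrCl2 (0.25 equiv), CH2Cl2, 0 °C → rt; I2, THF, −30 °C; aq. K2CO3
Reagents that add atoms: trimethylaluminium, C[Al](C)C; iodine, [I][I]
Why: Zirconium-catalysed carboalumination (Negishi) adds methyl and aluminium syn to the terminal alkyne with methyl on the inner carbon C19, iodinolysis goes with retention to the E alkenyl iodide, the hydroxyl is masked in the flask as its aluminium alkoxide, and the internal Z alkene is not carbometallated.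

Step 7
Reactants: 11 (2Z,5E)-6-iodo-5-methylhexa-2,5-dien-1-ol
Product: 12 (2Z,5E)-1-bromo-6-iodo-5-methylhexa-2,5-diene
Conditions: CBr4, PPh3, CH2Cl2, −20 °C
Reagents that add atoms: carbon tetrabromide, BrC(Br)(Br)Br
Why: A second Appel bromination at low temperature activates C23 as the primary Z-allylic bromide, which should be used without storage to avoid Z to E drift.

Step 8
Reactants: 3 (2R,5R)-2-tert-butyl-5-methyl-1,3-dioxolan-4-one; 12 (2Z,5E)-1-bromo-6-iodo-5-methylhexa-2,5-diene
Product: 14 (2R,5S)-2-tert-butyl-5-[(2Z,5E)-6-iodo-5-methylhexa-2,5-dien-1-yl]-5-methyl-1,3-dioxolan-4-one, via lithium enolate 13 (not isolated)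
Conditions: LiN(iPr)2, THF, −78 °C (3 added to the base); then 12, THF–DMPU, −78 → −30 °C
Reagents that add atoms: lithium diisopropylamide, [Li+].CC(C)[N-]C(C)C (lithium kept only in 13)
Why: LiN(iPr)2 removes the C24 proton of 3 and gives the planar lithium enolate 13, in which C24 is trigonal and the acetal carbon is the only stereocentre left; 13 then displaces bromide from the primary allylic carbon C23 of 12 in an SN2 step and forms C23–C24. The closest known reaction type is the diastereoselective alkylation of 2-tert-butyl-5-methyl-1,3-dioxolan-4-one enolates with allylic halides (self-regeneration of a stereocentre). No ring is closed; the dioxolanone is only a carrier. The one new stereocentre, C24, is controlled by the tert-butyl group on the acetal carbon: it blocks one face of the five-membered enolate, the electrophile enters anti to it, C23 takes the place of the former hydrogen, and the (R)-lactate arrangement returns as the (24S) quaternary centre. The step needs facial selectivity, SN2 rather than SN2′ attack, retention of the Z alkene and an untouched alkenyl iodide; these should be secured by the rigid acetal, by the unhindered primary C23 next to a substituted γ-carbon, by staying at or below −30 °C, and by the inertness of an sp2 carbon–iodine bond towards a stabilised enolate. Adding 3 to the base at −78 °C and using 12 at once should hold back self-condensation of 13.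

Step 9
Reactants: 14 (2R,5S)-2-tert-butyl-5-[(2Z,5E)-6-iodo-5-methylhexa-2,5-dien-1-yl]-5-methyl-1,3-dioxolan-4-one
Product: 15 2-(trimethylsilyl)ethyl (2S,4Z,7E)-2-hydroxy-8-iodo-2,7-dimethylocta-4,7-dienoate
Conditions: Me3SiCH2CH2OH, NaH, THF, 0 °C; H2O
Reagents that add atoms: 2-(trimethylsilyl)ethanol, C[Si](C)(C)CCO
Why: Alkoxide transesterification: the alkoxide attacks the acylal-type carbonyl C25, the hemiacetal alkoxide set free collapses to pivalaldehyde, and since no bond to C24 is touched its configuration is kept.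

Step 10
Reactants: 15 2-(trimethylsilyl)ethyl (2S,4Z,7E)-2-hydroxy-8-iodo-2,7-dimethylocta-4,7-dienoate
Product: 16 2-(trimethylsilyl)ethyl (2S,4Z,7E)-8-iodo-2,7-dimethyl-2-(triethylsilyloxy)octa-4,7-dienoate
Conditions: TESOTf, 2,6-lutidine, CH2Cl2, −78 → 0 °C
Reagents that add atoms: triethylsilyl triflate, CC[Si](CC)(CC)OS(=O)(=O)C(F)(F)F
Why: Silyl triflate silylation is the standard way to cap a hindered tertiary alcohol, and it keeps C24–OH out of the later acylation chemistry.

Step 11
Reactants: 17 (R)-4-benzyloxazolidin-2-one; 18 benzyloxyacetyl chloride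
Product: 19 (R)-4-benzyl-3-[(benzyloxy)acetyl]oxazolidin-2-one
Conditions: Et3N, DMAP (cat.), CH2Cl2, 0 °C → rt
Reagents that add atoms: none
Why: DMAP-catalysed N-acylation of the oxazolidinone with an acid chloride gives the glycolate imide needed for the aldol reaction.

Step 12
Reactants: 19 (R)-4-benzyl-3-[(benzyloxy)acetyl]oxazolidin-2-one; 20 (S)-citronellal
Product: 22 (R)-4-benzyl-3-[(2R,3S,5S)-2-(benzyloxy)-3-hydroxy-5,9-dimethyldec-8-enoyl]oxazolidin-2-one, via boron enolate 21 (not isolated)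
Conditions: Bu2BOTf, Et3N, CH2Cl2, −78 → 0 °C; 20, −78 → 0 °C; H2O2, MeOH–pH 7 buffer
Reagents that add atoms: dibutylboron triflate, CCCCB(CCCC)OS(=O)(=O)C(F)(F)F (boron and butyl groups kept only in 21)
Why: Evans syn aldol reaction: soft enolisation gives the Z boron enolate, which reacts through a Zimmerman–Traxler chair on the face left open by the benzyl group of the (R)-auxiliary, so that C15 (S) and C16 (R) are set syn under reagent control irrespective of the remote C13 methyl group of 20.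

Step 13
Reactants: 22 (R)-4-benzyl-3-[(2R,3S,5S)-2-(benzyloxy)-3-hydroxy-5,9-dimethyldec-8-enoyl]oxazolidin-2-one
Product: 23 (R)-4-benzyl-3-[(2R,3S,5S)-2-(benzyloxy)-3-methoxy-5,9-dimethyldec-8-enoyl]oxazolidin-2-one
Conditions: Me3OBF4, 1,8-bis(dimethylamino)naphthalene, 4 Å molecular sieves, CH2Cl2, rt
Reagents that add atoms: trimethyloxonium tetrafluoroborate, C[O+](C)C.F[B-](F)(F)F
Why: O-Methylation with Meerwein salt and a non-nucleophilic proton scavenger works without alkoxide formation, so retro-aldol cleavage and epimerisation at C16 should not occur.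

Step 14
Reactants: 23 (R)-4-benzyl-3-[(2R,3S,5S)-2-(benzyloxy)-3-methoxy-5,9-dimethyldec-8-enoyl]oxazolidin-2-one
Product: 24 (2S,3S,5S)-2-(benzyloxy)-3-methoxy-5,9-dimethyldec-8-en-1-ol
Conditions: LiBH4, MeOH, Et2O, 0 °C; aq. NaOH
Reagents that add atoms: none
Why: Reductive removal of the auxiliary with LiBH4 turns the imide carbonyl C17 into the primary alcohol and returns the oxazolidinone, while the ethers and the alkene are inert.

Step 15
Reactants: 24 (2S,3S,5S)-2-(benzyloxy)-3-methoxy-5,9-dimethyldec-8-en-1-ol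
Product: 25 (2S,3S,5S)-3-methoxy-5,9-dimethyldec-8-ene-1,2-diol
Conditions: Li, NH3 (l), THF, −78 °C; NH4Cl
Reagents that add atoms: none
Why: Dissolving-metal (Birch-type) debenzylation cleaves the benzylic C–O bond by electron transfer and spares the isolated trisubstituted alkene and the alkyl methyl ether.

Step 16
Reactants: 25 (2S,3S,5S)-3-methoxy-5,9-dimethyldec-8-ene-1,2-diol
Product: 26 (2S,3S,5S)-1,2-bis(tert-butyldimethylsilyloxy)-3-methoxy-5,9-dimethyldec-8-ene
Conditions: TBSOTf (2.5 equiv), 2,6-lutidine, CH2Cl2, 0 °C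
Reagents that add atoms: tert-butyldimethylsilyl triflate, CC(C)(C)[Si](C)(C)OS(=O)(=O)C(F)(F)F
Why: Double silylation with the silyl triflate covers the primary C17 and the hindered secondary C16 hydroxyl in one step and places at C16 a non-chelating group that suits step 27 and falls in step 30.

Step 17
Reactants: 26 (2S,3S,5S)-1,2-bis(tert-butyldimethylsilyloxy)-3-methoxy-5,9-dimethyldec-8-ene
Product: 27 (4S,6S,7S)-7,8-bis(tert-butyldimethylsilyloxy)-6-methoxy-4-methyloctanal
Conditions: OsO4 (cat.), NaIO4, 2,6-lutidine, dioxane–H2O, rt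
Reagents that add atoms: osmium tetroxide, O=[Os](=O)(=O)=O; sodium periodate, [Na+].[O-]I(=O)(=O)=O
Why: Lemieux–Johnson cleavage (catalytic dihydroxylation and periodate scission) of the only alkene releases the C10 aldehyde and acetone without over-oxidation.

Step 18
Reactants: 27 (4S,6S,7S)-7,8-bis(tert-butyldimethylsilyloxy)-6-methoxy-4-methyloctanal; 28 L-serine methyl ester hydrochloride
Product: 30 methyl 2-[(3S,5S,6S)-6,7-bis(tert-butyldimethylsilyloxy)-5-methoxy-3-methylheptyl]-1,3-oxazole-4-carboxylate, via oxazolidine 29 (not isolated)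
Conditions: Et3N, MgSO4, THF, rt; then BrCCl3, DBU, CH2Cl2, 0 °C → rt
Reagents that add atoms: none
Why: Condensation of an aldehyde with a serine ester to an oxazolidine, followed by twofold bromination–dehydrobromination with BrCCl3 and DBU, is a known direct route to 2-substituted oxazole-4-carboxylates; it closes ring A by forming N–C10 and O–C10 and erases the serine stereocentre.

Step 19
Reactants: 30 methyl 2-[(3S,5S,6S)-6,7-bis(tert-butyldimethylsilyloxy)-5-methoxy-3-methylheptyl]-1,3-oxazole-4-carboxylate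
Product: 32 1-{2-[(3S,5S,6S)-6,7-bis(tert-butyldimethylsilyloxy)-5-methoxy-3-methylheptyl]-1,3-oxazol-4-yl}ethanone, via Weinreb amide 31 (not isolated)
Conditions: MeNH(OMe)·HCl, iPrMgCl, THF, −20 °C; then MeMgBr, 0 °C; aq. NH4Cl
Reagents that add atoms: methylmagnesium bromide, C[Mg]Br; N,O-dimethylhydroxylamine hydrochloride, CNOC.Cl (atoms kept only in 31)
Why: Weinreb ketone synthesis run in one flask: the magnesium amide converts the ester into the N-methoxy-N-methylamide, whose chelated tetrahedral adduct with MeMgBr stops at the ketone stage and delivers C7 with its methyl group.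

Step 20
Reactants: 32 1-{2-[(3S,5S,6S)-6,7-bis(tert-butyldimethylsilyloxy)-5-methoxy-3-methylheptyl]-1,3-oxazol-4-yl}ethanone
Product: 33 (E)-3-{2-[(3S,5S,6S)-6,7-bis(tert-butyldimethylsilyloxy)-5-methoxy-3-methylheptyl]-1,3-oxazol-4-yl}-N-methoxy-N-methylbut-2-enamide
Conditions: (EtO)2P(O)CH2C(O)N(OMe)Me, NaH, THF, 0 °C → 40 °C
Reagents that add atoms: diethyl {2-[methoxy(methyl)amino]-2-oxoethyl}phosphonate, CCOP(=O)(CC(=O)N(C)OC)OCC
Why: Horner–Wadsworth–Emmons olefination of the heteroaryl methyl ketone should place the bulky oxazole trans to the amide carbonyl and thus give the E C6=C7 alkene, any Z isomer being removable by chromatography.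

Step 21
Reactants: 33 (E)-3-{2-[(3S,5S,6S)-6,7-bis(tert-butyldimethylsilyloxy)-5-methoxy-3-methylheptyl]-1,3-oxazol-4-yl}-N-methoxy-N-methylbut-2-enamide
Product: 34 (E)-3-{2-[(3S,5S,6S)-6,7-bis(tert-butyldimethylsilyloxy)-5-methoxy-3-methylheptyl]-1,3-oxazol-4-yl}but-2-enal
Conditions: iBu2AlH, THF, −78 °C; aq. Rochelle salt
Reagents that add atoms: none
Why: Reduction of a Weinreb amide with iBu2AlH stops at the chelated hemiaminal and gives the enal on work-up, which saves the usual reduction–reoxidation pair.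

Step 22
Reactants: 34 (E)-3-{2-[(3S,5S,6S)-6,7-bis(tert-butyldimethylsilyloxy)-5-methoxy-3-methylheptyl]-1,3-oxazol-4-yl}but-2-enal
Product: 35 (2E,4R,5S)-2-{2-[(3S,5S,6S)-6,7-bis(tert-butyldimethylsilyloxy)-5-methoxy-3-methylheptyl]-1,3-oxazol-4-yl}-5-methylhepta-2,6-dien-4-ol
Conditions: cis-but-2-ene, n-BuLi, KOtBu, THF, −78 → −45 °C; (+)-Ipc2BOMe, −78 °C; BF3·OEt2; 34, −78 °C; NaOH, H2O2
Reagents that add atoms: (Z)-crotyldiisopinocampheylborane made in the flask from cis-but-2-ene and (+)-Ipc2BOMe, C/C=C\CB([C@H]1C[C@H]2C[C@@H]([C@@H]1C)C2(C)C)[C@H]1C[C@H]2C[C@@H]([C@@H]1C)C2(C)C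
Why: Brown crotylboration: the Z crotylborane reacts through a closed chair transition state, so the Z geometry translates into the syn C4/C5 relationship, and the isopinocampheyl groups derived from (−)-α-pinene direct attack to the aldehyde face that gives (4S,5R), the remote centres having no say.

Step 23
Reactants: 35 (2E,4R,5S)-2-{2-[(3S,5S,6S)-6,7-bis(tert-butyldimethylsilyloxy)-5-methoxy-3-methylheptyl]-1,3-oxazol-4-yl}-5-methylhepta-2,6-dien-4-ol
Product: 36 C5 tert-butyldimethylsilyl ether of 35 (C3–C17 tris-silyl ether with terminal alkene)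
Conditions: TBSOTf, 2,6-lutidine, CH2Cl2, −78 → 0 °C
Reagents that add atoms: tert-butyldimethylsilyl triflate, CC(C)(C)[Si](C)(C)OS(=O)(=O)C(F)(F)F
Why: Silyl triflate silylation protects the hindered allylic C5 alcohol under mild, non-ionising conditions.

Step 24
Reactants: 36 C3–C17 tris-silyl ether with terminal alkene; 37 methyl acrylate
Product: 38 methyl (2E,4S,5R,6E)-7-{2-[(3S,5S,6S)-6,7-bis(tert-butyldimethylsilyloxy)-5-methoxy-3-methylheptyl]-1,3-oxazol-4-yl}-5-(tert-butyldimethylsilyloxy)-4-methylocta-2,6-dienoate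
Conditions: second-generation Hoveyda–Grubbs catalyst, (H2IMes)Cl2Ru(=CH-C6H4-2-OiPr) (5 mol %), 37 (excess), CH2Cl2, reflux
Reagents that add atoms: none
Why: Olefin cross metathesis between the monosubstituted alkene and an excess of the electron-poor acrylate should give the E enoate selectively, the trisubstituted C6=C7 alkene being too hindered to take part.

Step 25
Reactants: 38 methyl (2E,4S,5R,6E)-7-{2-[(3S,5S,6S)-6,7-bis(tert-butyldimethylsilyloxy)-5-methoxy-3-methylheptyl]-1,3-oxazol-4-yl}-5-(tert-butyldimethylsilyloxy)-4-methylocta-2,6-dienoate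
Product: 39 methyl (2E,4S,5R,6E)-5-(tert-butyldimethylsilyloxy)-7-{2-[(3S,5S,6S)-6-(tert-butyldimethylsilyloxy)-7-hydroxy-5-methoxy-3-methylheptyl]-1,3-oxazol-4-yl}-4-methylocta-2,6-dienoate
Conditions: HF·pyridine, pyridine, THF, 0 °C
Reagents that add atoms: none
Why: Buffered HF·pyridine discriminates on steric grounds and should remove only the primary C17 silyl ether, leaving the two secondary ones.

Step 26
Reactants: 39 methyl (2E,4S,5R,6E)-5-(tert-butyldimethylsilyloxy)-7-{2-[(3S,5S,6S)-6-(tert-butyldimethylsilyloxy)-7-hydroxy-5-methoxy-3-methylheptyl]-1,3-oxazol-4-yl}-4-methylocta-2,6-dienoate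
Product: 40 methyl (2E,4S,5R,6E)-5-(tert-butyldimethylsilyloxy)-7-{2-[(3S,5S,6R)-6-(tert-butyldimethylsilyloxy)-5-methoxy-3-methyl-7-oxoheptyl]-1,3-oxazol-4-yl}-4-methylocta-2,6-dienoate (C1–C17 aldehyde)
Conditions: Dess–Martin periodinane, CH2Cl2, 0 °C → rt
Reagents that add atoms: none
Why: Dess–Martin oxidation under near-neutral conditions gives the α-silyloxy aldehyde without epimerisation at C16 or β-elimination of the C15 methoxy group, and 40 should be used at once.

Step 27
Reactants: 40 C1–C17 aldehyde; 16 2-(trimethylsilyl)ethyl (2S,4Z,7E)-8-iodo-2,7-dimethyl-2-(triethylsilyloxy)octa-4,7-dienoate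
Product: 42 C1–C25 seco ester with free (17S)-carbinol (16,17-anti), via alkenylchromium species 41 (not isolated)
Conditions: CrCl2 (excess), NiCl2 (1 mol %), DMSO, rt
Reagents that add atoms: chromium dichloride, Cl[Cr]Cl (chromium and chlorine kept only in 41)
Why: Nozaki–Hiyama–Kishi reaction: nickel-catalysed insertion gives the alkenylchromium species with retention of the E geometry, it adds chemoselectively to the aldehyde in the presence of both esters, and the polar Felkin–Anh model with the non-chelating C16 silyloxy group predicts the 16,17-anti carbinol, that is (17S).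

Step 28
Reactants: 42 C1–C25 seco ester with free (17S)-carbinol
Product: 43 C1–C25 seco acid (C1 carboxylic acid, free C17 hydroxyl)
Conditions: Me3SnOH, ClCH2CH2Cl, 80 °C; dilute aq. HCl wash
Reagents that add atoms: trimethyltin hydroxide, C[Sn](C)(C)O
Why: Ester cleavage with Me3SnOH is mild and sterically demanding, so the unhindered C1 methyl ester should be hydrolysed, while the silyl ethers and the C25 ester (shielded by the quaternary C24 and its larger alkyl group) stay.

Step 29
Reactants: 43 C1–C25 seco acid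
Product: 45 fully silylated macrolactone (5,16-bis-TBS ether, 24-TES ether, C25 2-(trimethylsilyl)ethyl ester), via mixed anhydride 44 (not isolated)
Conditions: 2,4,6-Cl3C6H2COCl, Et3N, THF, rt; then slow addition to DMAP, toluene, rt → 40 °C, high dilution
Reagents that add atoms: 2,4,6-trichlorobenzoyl chloride, O=C(Cl)c1c(Cl)cc(Cl)cc1Cl (atoms kept only in 44)
Why: Yamaguchi macrolactonisation: the acyl group of the mixed anhydride is passed to DMAP and trapped by the only free hydroxyl (C17) under high dilution, closing ring B by C1–O bond formation with retention at C17.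

Step 30
Reactants: 45 fully silylated macrolactone
Product: 46 target CNP0112511.2
Conditions: (Me2N)3S·Me3SiF2 (TASF, excess), DMF, 0 °C → rt; aq. NH4Cl
Reagents that add atoms: none
Why: All four protecting groups are silicon-based, so a mild anhydrous fluoride source should cleave the three silyl ethers and fragment the 2-(trimethylsilyl)ethyl ester (to ethene) in one desilylation step, its low basicity limiting acyl shift from O17 to the freed O16.

**Compound list**
1 | (R)-lactic acid | C[C@@H](O)C(=O)O | starting material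
2 | pivalaldehyde | CC(C)(C)C=O | starting material
3 | (2R,5R)-2-tert-butyl-5-methyl-1,3-dioxolan-4-one (cis) | CC(C)(C)[C@H]1OC(=O)[C@@H](C)O1 | intermediate
4 | cis-but-2-ene-1,4-diol | OC/C=C\CO | starting material
5 | (Z)-4-(tert-butyldimethylsilyloxy)but-2-en-1-ol | CC(C)(C)[Si](C)(C)OC/C=C\CO | intermediate
6 | (Z)-1-bromo-4-(tert-butyldimethylsilyloxy)but-2-ene | CC(C)(C)[Si](C)(C)OC/C=C\CBr | intermediate
7 | ethynyltrimethylsilane | C#C[Si](C)(C)C | starting material
8 | tert-butyldimethyl{[(Z)-6-(trimethylsilyl)hex-2-en-5-yn-1-yl]oxy}silane | CC(C)(C)[Si](C)(C)OC/C=C\CC#C[Si](C)(C)C | intermediate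
9 | (Z)-hex-2-en-5-yn-1-ol | OC/C=C\CC#C | intermediate
10 | (2Z,5E)-alkenyldimethylalane, hydroxyl as dimethylaluminium alkoxide (not isolated) | C[Al](C)OC/C=C\C/C(C)=C/[Al](C)C | intermediate
11 | (2Z,5E)-6-iodo-5-methylhexa-2,5-dien-1-ol | OC/C=C\C/C(C)=C/I | intermediate
12 | (2Z,5E)-1-bromo-6-iodo-5-methylhexa-2,5-diene | BrC/C=C\C/C(C)=C/I | intermediate
13 | lithium enolate of 3 (not isolated) | CC(C)(C)[C@H]1OC([O-])=C(C)O1.[Li+] | intermediate
14 | (2R,5S)-2-tert-butyl-5-[(2Z,5E)-6-iodo-5-methylhexa-2,5-dien-1-yl]-5-methyl-1,3-dioxolan-4-one | CC(C)(C)[C@H]1OC(=O)[C@](C)(C/C=C\C/C(C)=C/I)O1 | intermediate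
15 | 2-(trimethylsilyl)ethyl (2S,4Z,7E)-2-hydroxy-8-iodo-2,7-dimethylocta-4,7-dienoate | I/C=C(\C)C/C=C\C[C@](C)(O)C(=O)OCC[Si](C)(C)C | intermediate
16 | 2-(trimethylsilyl)ethyl (2S,4Z,7E)-8-iodo-2,7-dimethyl-2-(triethylsilyloxy)octa-4,7-dienoate | I/C=C(\C)C/C=C\C[C@](C)(O[Si](CC)(CC)CC)C(=O)OCC[Si](C)(C)C | intermediate
17 | (R)-4-benzyloxazolidin-2-one | O=C1OC[C@@H](Cc2ccccc2)N1 | starting material
18 | benzyloxyacetyl chloride | O=C(Cl)COCc1ccccc1 | starting material
19 | (R)-4-benzyl-3-[(benzyloxy)acetyl]oxazolidin-2-one | O=C1OC[C@@H](Cc2ccccc2)N1C(=O)COCc1ccccc1 | intermediate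
20 | (S)-citronellal | O=CC[C@@H](C)CCC=C(C)C | starting material
21 | (Z)-dibutylboron enolate of 19 (not isolated) | CCCCB(CCCC)O/C(=C\OCc1ccccc1)N1C(=O)OC[C@H]1Cc1ccccc1 | intermediate
22 | (R)-4-benzyl-3-[(2R,3S,5S)-2-(benzyloxy)-3-hydroxy-5,9-dimethyldec-8-enoyl]oxazolidin-2-one | O=C1OC[C@@H](Cc2ccccc2)N1C(=O)[C@H](OCc1ccccc1)[C@@H](O)C[C@@H](C)CCC=C(C)C | intermediate
23 | (R)-4-benzyl-3-[(2R,3S,5S)-2-(benzyloxy)-3-methoxy-5,9-dimethyldec-8-enoyl]oxazolidin-2-one | O=C1OC[C@@H](Cc2ccccc2)N1C(=O)[C@H](OCc1ccccc1)[C@@H](OC)C[C@@H](C)CCC=C(C)C | intermediate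
24 | (2S,3S,5S)-2-(benzyloxy)-3-methoxy-5,9-dimethyldec-8-en-1-ol | OC[C@H](OCc1ccccc1)[C@@H](OC)C[C@@H](C)CCC=C(C)C | intermediate
25 | (2S,3S,5S)-3-methoxy-5,9-dimethyldec-8-ene-1,2-diol | OC[C@H](O)[C@@H](OC)C[C@@H](C)CCC=C(C)C | intermediate
26 | (2S,3S,5S)-1,2-bis(tert-butyldimethylsilyloxy)-3-methoxy-5,9-dimethyldec-8-ene | CC(C)(C)[Si](C)(C)OC[C@H](O[Si](C)(C)C(C)(C)C)[C@@H](OC)C[C@@H](C)CCC=C(C)C | intermediate
27 | (4S,6S,7S)-7,8-bis(tert-butyldimethylsilyloxy)-6-methoxy-4-methyloctanal | CC(C)(C)[Si](C)(C)OC[C@H](O[Si](C)(C)C(C)(C)C)[C@@H](OC)C[C@@H](C)CCC=O | intermediate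
28 | L-serine methyl ester hydrochloride | COC(=O)[C@@H](N)CO.Cl | starting material
29 | methyl (4S)-2-alkyloxazolidine-4-carboxylate from 27 and 28, epimeric at ring C2 (not isolated) | CC(C)(C)[Si](C)(C)OC[C@H](O[Si](C)(C)C(C)(C)C)[C@@H](OC)C[C@@H](C)CCC1N[C@@H](CO1)C(=O)OC | intermediate
30 | methyl 2-[(3S,5S,6S)-6,7-bis(tert-butyldimethylsilyloxy)-5-methoxy-3-methylheptyl]-1,3-oxazole-4-carboxylate | CC(C)(C)[Si](C)(C)OC[C@H](O[Si](C)(C)C(C)(C)C)[C@@H](OC)C[C@@H](C)CCc1nc(co1)C(=O)OC | intermediate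
31 | N-methoxy-N-methylamide corresponding to 30 (not isolated) | CC(C)(C)[Si](C)(C)OC[C@H](O[Si](C)(C)C(C)(C)C)[C@@H](OC)C[C@@H](C)CCc1nc(co1)C(=O)N(C)OC | intermediate
32 | 1-{2-[(3S,5S,6S)-6,7-bis(tert-butyldimethylsilyloxy)-5-methoxy-3-methylheptyl]-1,3-oxazol-4-yl}ethanone | CC(C)(C)[Si](C)(C)OC[C@H](O[Si](C)(C)C(C)(C)C)[C@@H](OC)C[C@@H](C)CCc1nc(co1)C(C)=O | intermediate
33 | (E)-3-{2-[(3S,5S,6S)-6,7-bis(tert-butyldimethylsilyloxy)-5-methoxy-3-methylheptyl]-1,3-oxazol-4-yl}-N-methoxy-N-methylbut-2-enamide | CC(C)(C)[Si](C)(C)OC[C@H](O[Si](C)(C)C(C)(C)C)[C@@H](OC)C[C@@H](C)CCc1nc(co1)/C(C)=C/C(=O)N(C)OC | intermediate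
34 | (E)-3-{2-[(3S,5S,6S)-6,7-bis(tert-butyldimethylsilyloxy)-5-methoxy-3-methylheptyl]-1,3-oxazol-4-yl}but-2-enal | CC(C)(C)[Si](C)(C)OC[C@H](O[Si](C)(C)C(C)(C)C)[C@@H](OC)C[C@@H](C)CCc1nc(co1)/C(C)=C/C=O | intermediate
35 | (2E,4R,5S)-2-{2-[(3S,5S,6S)-6,7-bis(tert-butyldimethylsilyloxy)-5-methoxy-3-methylheptyl]-1,3-oxazol-4-yl}-5-methylhepta-2,6-dien-4-ol | CC(C)(C)[Si](C)(C)OC[C@H](O[Si](C)(C)C(C)(C)C)[C@@H](OC)C[C@@H](C)CCc1nc(co1)/C(C)=C/[C@H](O)[C@@H](C)C=C | intermediate
36 | C5 tert-butyldimethylsilyl ether of 35 (4S,5R,13S,15S,16S in target numbering) | CC(C)(C)[Si](C)(C)OC[C@H](O[Si](C)(C)C(C)(C)C)[C@@H](OC)C[C@@H](C)CCc1nc(co1)/C(C)=C/[C@H](O[Si](C)(C)C(C)(C)C)[C@@H](C)C=C | intermediate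
37 | methyl acrylate | C=CC(=O)OC | starting material
38 | methyl (2E,4S,5R,6E)-7-{2-[(3S,5S,6S)-6,7-bis(tert-butyldimethylsilyloxy)-5-methoxy-3-methylheptyl]-1,3-oxazol-4-yl}-5-(tert-butyldimethylsilyloxy)-4-methylocta-2,6-dienoate | CC(C)(C)[Si](C)(C)OC[C@H](O[Si](C)(C)C(C)(C)C)[C@@H](OC)C[C@@H](C)CCc1nc(co1)/C(C)=C/[C@H](O[Si](C)(C)C(C)(C)C)[C@@H](C)/C=C/C(=O)OC | intermediate
39 | C17 primary alcohol derived from 38 | OC[C@H](O[Si](C)(C)C(C)(C)C)[C@@H](OC)C[C@@H](C)CCc1nc(co1)/C(C)=C/[C@H](O[Si](C)(C)C(C)(C)C)[C@@H](C)/C=C/C(=O)OC | intermediate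
40 | C1–C17 aldehyde (4S,5R,13S,15S,16R) | O=C[C@H](O[Si](C)(C)C(C)(C)C)[C@@H](OC)C[C@@H](C)CCc1nc(co1)/C(C)=C/[C@H](O[Si](C)(C)C(C)(C)C)[C@@H](C)/C=C/C(=O)OC | intermediate
41 | (E)-alkenylchromium dichloride from 16 (not isolated) | Cl[Cr](Cl)/C=C(\C)C/C=C\C[C@](C)(O[Si](CC)(CC)CC)C(=O)OCC[Si](C)(C)C | intermediate
42 | C1–C25 seco ester, (17S)-carbinol anti to C16–OTBS (4S,5R,13S,15S,16S,17S,24S; C16 reads S only because the free C17–OH lowers the rank of C17, the spatial arrangement being that of 46) | C[Si](C)(C)CCOC(=O)[C@@](C)(O[Si](CC)(CC)CC)C/C=C\C/C(C)=C/[C@H](O)[C@H](O[Si](C)(C)C(C)(C)C)[C@@H](OC)C[C@@H](C)CCc1nc(co1)/C(C)=C/[C@H](O[Si](C)(C)C(C)(C)C)[C@@H](C)/C=C/C(=O)OC | intermediate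
43 | C1–C25 seco acid (C1 acid of 42) | C[Si](C)(C)CCOC(=O)[C@@](C)(O[Si](CC)(CC)CC)C/C=C\C/C(C)=C/[C@H](O)[C@H](O[Si](C)(C)C(C)(C)C)[C@@H](OC)C[C@@H](C)CCc1nc(co1)/C(C)=C/[C@H](O[Si](C)(C)C(C)(C)C)[C@@H](C)/C=C/C(=O)O | intermediate
44 | 2,4,6-trichlorobenzoic mixed anhydride of 43 (not isolated) | C[Si](C)(C)CCOC(=O)[C@@](C)(O[Si](CC)(CC)CC)C/C=C\C/C(C)=C/[C@H](O)[C@H](O[Si](C)(C)C(C)(C)C)[C@@H](OC)C[C@@H](C)CCc1nc(co1)/C(C)=C/[C@H](O[Si](C)(C)C(C)(C)C)[C@@H](C)/C=C/C(=O)OC(=O)c1c(Cl)cc(Cl)cc1Cl | intermediate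
45 | silylated macrolactone (4S,5R,13S,15S,16R,17S,24S; 2E,6E,18E,21Z) | CO[C@H]1C[C@@H](C)CCc2nc(co2)/C(C)=C/[C@H](O[Si](C)(C)C(C)(C)C)[C@@H](C)/C=C/C(=O)O[C@@H](/C=C(\C)C/C=C\C[C@](C)(O[Si](CC)(CC)CC)C(=O)OCC[Si](C)(C)C)[C@@H]1O[Si](C)(C)C(C)(C)C | intermediate
46 | CNP0112511.2 (4S,5R,13S,15S,16R,17S,24S; 2E,6E,18E,21Z) | CO[C@H]1C[C@@H](C)CCc2nc(co2)/C(C)=C/[C@H](O)[C@@H](C)/C=C/C(=O)O[C@@H](/C=C(\C)C/C=C\C[C@](C)(O)C(=O)O)[C@@H]1O | target

**Step count**
Total step count: 30.
Longest linear sequence: 20 steps (steps 11–30, from 17 and 18). The side-chain branch runs over 13 steps (steps 2–10 and 27–30).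

**Steps most likely to fail**

- **Step 27.**
  - **Risk:** Facial selectivity at the C17 aldehyde may be poor, because Felkin–Anh control by an α-silyloxy group is often modest in chromium additions. A slow coupling would also give the sensitive aldehyde time to degrade.
  - **Fallback:** It sets out from 40 and 16 and returns at 45. The two C17 epimers are separated and 42 goes on as planned. The (17R)-epimer of the seco ester F1 is hydrolysed with Me3SnOH to the (17R)-seco acid F2. F2 is cyclised under Mitsunobu conditions (PPh3, DIAD, toluene, high dilution). Here the alcohol is activated instead of the acid, the carboxylate displaces the oxyphosphonium group with inversion at C17, and both epimers end in the same lactone 45.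

- **Step 18.**
  - **Risk:** The oxazolidine of an unbranched, enolisable aldehyde may form incompletely. During the oxidation it may also be lost through enamine formation and α-bromination.
  - **Fallback:** It sets out from 27 and returns at 30. Pinnick oxidation (NaClO2, NaH2PO4, 2-methylbut-2-ene, tBuOH–H2O) gives (4S,6S,7S)-7,8-bis(tert-butyldimethylsilyloxy)-6-methoxy-4-methyloctanoic acid F3. Coupling with 28 (EDC·HCl, HOBt, iPr2NEt, CH2Cl2) gives the N-acyl-L-serine methyl ester F4. Cyclodehydration with Deoxo-Fluor at −20 °C gives the methyl (4S)-4,5-dihydrooxazole-4-carboxylate F5. A single BrCCl3–DBU oxidation then aromatises F5 to 30.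

- **Step 29.**
  - **Risk:** Activating the 2-enoic acid in the presence of DMAP may cause E/Z isomerisation or deconjugation with loss of the C4 stereocentre. Oligomerisation may also compete with ring closure.
  - **Fallback:** It sets out from 36 and returns at 45, and it closes ring B at C2=C3 instead of at C1–O.
    - Buffered HF·pyridine converts 36 into the C17 primary alcohol with terminal alkene F6.
    - Dess–Martin oxidation gives the C3–C17 aldehyde F7.
    - Nozaki–Hiyama–Kishi coupling with 16 gives the (17S)-carbinol with terminal alkene F8.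
    - Acryloyl chloride and iPr2NEt give the C17 acrylate F9.
    - Ring-closing metathesis with the second-generation Grubbs catalyst (CH2Cl2, reflux, high dilution) joins the acrylate to the only monosubstituted alkene and gives 45. Steps 24 and 28 then become unnecessary.

Further compounds
F1 | step 27 | (17R)-epimer of seco ester 42 | C[Si](C)(C)CCOC(=O)[C@@](C)(O[Si](CC)(CC)CC)C/C=C\C/C(C)=C/[C@@H](O)[C@H](O[Si](C)(C)C(C)(C)C)[C@@H](OC)C[C@@H](C)CCc1nc(co1)/C(C)=C/[C@H](O[Si](C)(C)C(C)(C)C)[C@@H](C)/C=C/C(=O)OC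
F2 | step 27 | (17R)-seco acid | C[Si](C)(C)CCOC(=O)[C@@](C)(O[Si](CC)(CC)CC)C/C=C\C/C(C)=C/[C@@H](O)[C@H](O[Si](C)(C)C(C)(C)C)[C@@H](OC)C[C@@H](C)CCc1nc(co1)/C(C)=C/[C@H](O[Si](C)(C)C(C)(C)C)[C@@H](C)/C=C/C(=O)O
F3 | step 18 | (4S,6S,7S)-7,8-bis(tert-butyldimethylsilyloxy)-6-methoxy-4-methyloctanoic acid | CC(C)(C)[Si](C)(C)OC[C@H](O[Si](C)(C)C(C)(C)C)[C@@H](OC)C[C@@H](C)CCC(=O)O
F4 | step 18 | N-acyl-L-serine methyl ester from F3 and 28 | CC(C)(C)[Si](C)(C)OC[C@H](O[Si](C)(C)C(C)(C)C)[C@@H](OC)C[C@@H](C)CCC(=O)N[C@@H](CO)C(=O)OC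
F5 | step 18 | methyl (4S)-2-alkyl-4,5-dihydrooxazole-4-carboxylate from F4 | CC(C)(C)[Si](C)(C)OC[C@H](O[Si](C)(C)C(C)(C)C)[C@@H](OC)C[C@@H](C)CCC1=N[C@@H](CO1)C(=O)OC
F6 | step 29 | C17 primary alcohol with terminal alkene, from 36 | OC[C@H](O[Si](C)(C)C(C)(C)C)[C@@H](OC)C[C@@H](C)CCc1nc(co1)/C(C)=C/[C@H](O[Si](C)(C)C(C)(C)C)[C@@H](C)C=C
F7 | step 29 | C3–C17 aldehyde with terminal alkene | O=C[C@H](O[Si](C)(C)C(C)(C)C)[C@@H](OC)C[C@@H](C)CCc1nc(co1)/C(C)=C/[C@H](O[Si](C)(C)C(C)(C)C)[C@@H](C)C=C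
F8 | step 29 | (17S)-carbinol with terminal alkene, from F7 and 16 | C[Si](C)(C)CCOC(=O)[C@@](C)(O[Si](CC)(CC)CC)C/C=C\C/C(C)=C/[C@H](O)[C@H](O[Si](C)(C)C(C)(C)C)[C@@H](OC)C[C@@H](C)CCc1nc(co1)/C(C)=C/[C@H](O[Si](C)(C)C(C)(C)C)[C@@H](C)C=C
F9 | step 29 | C17 acrylate of F8 | C[Si](C)(C)CCOC(=O)[C@@](C)(O[Si](CC)(CC)CC)C/C=C\C/C(C)=C/[C@H](OC(=O)C=C)[C@H](O[Si](C)(C)C(C)(C)C)[C@@H](OC)C[C@@H](C)CCc1nc(co1)/C(C)=C/[C@H](O[Si](C)(C)C(C)(C)C)[C@@H](C)C=C
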